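Readings and results were computed for substances that don't exist; scatter was added.

Molar per hour was the unit I reckoned in, since L sits in these flasks as a solid.

in all of them: G 51 mM (held)
- teal: L 0.56 M; temperature 35 °C; run made earlier
- grey: L 0.88 M; temperature 57 °C; run made earlier
- epsilon: L 0.40 M; at 25 °C until 12 h, from then on at 65 °C; time 40 h
- delta: L 0.40 M; at 65 °C throughout; time 40 h

| run | time / h | Q / % | D / % |
|---|---|---|---|
| teal | 6.00 | 2.4 | 0.2 |
| teal | 12.0 | 6.3 | 3.5 |
| teal | 20.0 | 10.2 | 8.4 |
| teal | 25.0 | 12.0 | 13.7 |
| teal | 30.0 | 12.8 | 18.4 |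
| grey | 2.00 | 1.2 | 0.2 |
| grey | 4.00 | 2.5 | 1.5 |
| grey | 6.00 | 3.4 | 1.5 |
| grey | 8.00 | 5.2 | 2.8 |
| grey | 10.0 | 5.8 | 5.5 |

(scatter of a reading: 0.5 percentage points)

1. which of the two ends with the higher share of Q in all that became Q or D ("neither" if they lie within 2 percentage points) (epsilon / delta / neither)
2. share of Q in all that became Q or D, epsilon
3. share of Q in all that became Q or D, delta

- solid, in amounts per volume of the solution: L
- at the start none of G is in solution
- at the start none of L is in solution
- what has only dissolved of L counts as not reacted

1. I wrote the balance of L, the limiting reagent, since G is held. As far as the readings show, charged L goes to Q or D, so Q plus D in molar measures the L used.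

2. The bench rule for a suspended solid is a steady feed, the same in M/h whatever the charge. At its last reading the grey run gave 0.00994 M h⁻¹, and the teal run gave 0.00582 M h⁻¹.

3. The rule ends where the solid ends. So I named the run-out time, the charged [L] divided by the feed. For delta, lending it the grey feed, this is 40.2 h. The asked time divided by it is 0.994, so delta stands on the border. For epsilon I lent the teal feed to the cool stretch and the grey feed to the rest, which gave 45.2 h, later than delta.

4. Over the last two readings of the teal run, Q went from 12.0% to 12.8%, with a scatter of 0.5 percentage points, while D went from 13.7% to 18.4%. I therefore expected Q to change slowly while the feed lasted and to fall afterwards, and I committed to epsilon ending higher.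

5. The forecast answered neither, with 13% for epsilon and 11% for delta, holding that “the 28 h there erases any memory of the cool start”; there my reckoning differed.

6. The simulation gave epsilon: 14.8% for epsilon against 8.99% for delta.

    G ⇌ Z, rate k1*(csat - [Z]) (kL = 1.43 h⁻¹)
    J + Z → Q (k = 2.51 M⁻¹ h⁻¹, Ea = 77.0 kJ mol⁻¹)
    Z + Q → D (k = 2.36 M⁻¹ h⁻¹, Ea = 50.0 kJ mol⁻¹)
    J ⇌ X (K = 0.720, k = 0.137 h⁻¹, Ea = 104 kJ mol⁻¹, ΔH = −44.0 kJ mol⁻¹)
    L ⇌ J, rate k5*(cs5 - [J]) while solid is left; crystals form when [J] > cs5 (solubility = 0.140 M, k = 0.0902 h⁻¹)
    2 Z → E (k = 20.0 M⁻¹ h⁻¹, Ea = 64.0 kJ mol⁻¹)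
    (constants at 25 °C)

The difference in temperature programme is the main reason for the gap: with that difference taken away, so that delta runs on epsilon's programme, delta gives 14.8% in place of 8.99%. Read at 15 h, delta stood at 37.3% of its run-out time, and its Q plus D was 38.2%, with 61% of L still there, solid or dissolved. Near the run-out time the delta answer is steep, moving by 5 percentage points at 37.3 h and at 44.0 h; at the asked time epsilon still held 1.60% of its charge as dissolved J, delta 0.196%.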